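Plan
1. Cuts: (a) the ring bond between the ketone carbon and the methyl-bearing epoxide carbon, C(=O)–C(CH3)(O); (b) the epoxide C–O bond at the CH carbon; (c) the exocyclic C=C of the α-alkylidene-γ-butyrolactone; (d) the CH(CO2Me)–CH(O) bond of the side chain.
2. Enabling feature: in the 14-membered carbocycle the array C(=O)–C(CH3)(O)–CH(O)–CH2–CH(isopropenyl)–CH2–CH= is (R)-carvone opened between ring C2 and C3 (C5 = isopropenyl carbon, C1 carbinol = epoxide CH, C2 = quaternary epoxide carbon as a methyl ketone, C3 = alkylidene CH as an aldehyde). The vicinal oxygens on the ketone carbon and the quaternary carbon are the retron of an aldehyde–ketone reductive coupling.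
3. Forward: carvone gives keto-aldehyde 5 (west). (S)-Lactone tosylate 6 gives lactone ester 12 (east) by a trans aldol and a lactone transposition through a terminal epoxide. Aldol addition and elimination join 5 and 12 through the (E)-alkylidene lactone.
4. Ring order: butyrolactone first; then the 14-membered carbocycle by titanium pinacol coupling (step 13); then the epoxide by mesylate displacement; last the 1,3-diketone by oxidation.
5. Stereochemistry: isopropenyl carbon and epoxide CH from carvone (the latter inverted on epoxide closure); lactone CH–O from 6 (glutamic acid pool); ester-bearing CH by the ring-controlled trans aldol; quaternary epoxide carbon by chelation control in step 13; alkene geometry by thermodynamic elimination.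

Key step: step 13

Assumption: the CH between the methyl ester and the ketone is doubly activated and epimerizable; it is set in step 5, carried through non-enolizing steps, and taken to keep (or to prefer) the drawn configuration after the buffered last oxidation. The silyloxy carbon that becomes this ketone is carried as a mixture of epimers. (PMB = 4-methoxybenzyl, TBS = tert-butyldimethylsilyl.)

Step 1
Reactants: 1 (R)-(−)-carvone
Product: 2 (−)-cis-carveol
Conditions: NaBH4, CeCl3·7H2O, MeOH, −20 °C
Reagents that add atoms: none
Why: Luche reduction should give clean 1,2-reduction, and axial hydride attack on the half-chair with equatorial isopropenyl should set the carbinol cis to the isopropenyl group, which is the configuration needed for the later inversion.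

Step 2
Reactants: 2 (−)-cis-carveol
Product: 3 syn-epoxy alcohol
Conditions: VO(acac)2 (cat.), t-BuOOH, CH2Cl2, 0 → 25 °C
Reagents that add atoms: tert-butyl hydroperoxide, CC(C)(C)OO
Why: hydroxyl-directed vanadium-catalysed epoxidation should oxidize only the allylic ring alkene, on the face of the OH, and leave the isopropenyl group alone; the epoxide configuration is of no consequence because both carbons become carbonyls.

Step 3
Reactants: 3 syn-epoxy alcohol
Product: 4 PMB ether of the epoxy alcohol
Conditions: NaH, 4-methoxybenzyl chloride, Bu4NI (cat.), DMF, 0 → 25 °C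
Reagents that add atoms: 4-methoxybenzyl chloride, COc1ccc(CCl)cc1
Why: Williamson etherification; the alkoxide is syn to the epoxide oxygen and so cannot undergo Payne rearrangement, and the ether later blocks over-cleavage and serves as the chelating group.

Step 4
Reactants: 4 PMB ether of the epoxy alcohol
Product: 5 west keto-aldehyde
Conditions: H5IO6, THF/H2O, 0 → 25 °C
Reagents that add atoms: water, O
Why: periodic acid should hydrolyse the trisubstituted epoxide and cleave the resulting glycol (Malaprade-type cleavage), turning ring C2 into the methyl ketone and C3 into the aldehyde without touching either stereocenter or the isopropenyl group.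

Step 5
Reactants: 6 (S)-lactone tosylate; 7 3-(TBS-oxy)propanal
Product: 8 trans-aldol lactone
Conditions: LDA, THF, −78 °C; then 7, −78 °C
Reagents that add atoms: none
Why: aldol addition of the lactone lithium enolate, in which the aldehyde should approach anti to the CH2OTs group and set the future ester-bearing stereocenter trans across the ring; the tosylate is inert at −78 °C and the new carbinol is later oxidized.

Step 6
Reactants: 8 trans-aldol lactone
Product: 9 bis-silyl ether lactone
Conditions: TBSOTf, 2,6-lutidine, CH2Cl2, −78 → 0 °C
Reagents that add atoms: tert-butyldimethylsilyl trifluoromethanesulfonate, CC(C)(C)[Si](C)(C)OS(=O)(=O)C(F)(F)F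
Why: standard silylation of the secondary alcohol, which blocks retro-aldol cleavage in the next step.

Step 7
Reactants: 9 bis-silyl ether lactone
Product: 10 epoxy methyl ester
Conditions: K2CO3, MeOH, 0 → 25 °C
Reagents that add atoms: methanol, CO
Why: methanolysis of the lactone followed by intramolecular Williamson closure of the liberated alkoxide onto the CH2OTs group fixes the carboxyl as the methyl ester irreversibly and keeps the carbinol configuration (its C–O bond is not broken).

Step 8
Reactants: 10 epoxy methyl ester
Product: 12 east lactone ester, via hydroxy ynol ether 11 (not isolated)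
Conditions: ethoxyacetylene, n-BuLi, THF, −78 °C; BF3·OEt2; then 10, −78 °C; then PPTS (cat.), wet CH2Cl2, 25 °C
Reagents that add atoms: ethoxyacetylene, C#COCC; water, O
Why: BF3-assisted alkynylation of the terminal epoxide carbon (Yamaguchi-type opening) followed by acid-catalysed hydration and lactonization of the γ-hydroxy ynol ether builds the second five-membered lactone on the side away from the methyl ester, with the carbinol center untouched.

Step 9
Reactants: 12 east lactone ester; 5 west keto-aldehyde
Product: 13 β-hydroxy lactone adduct
Conditions: LDA, THF, −78 °C; then 5, −78 °C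
Reagents that add atoms: none
Why: kinetic deprotonation should occur at the unhindered lactone CH2 and not at the tertiary ester α-carbon, and the lithium enolate should add to the aldehyde of 5 far faster than to its ketone (aldol addition); the two new stereocenters are removed in step 10.

Step 10
Reactants: 13 β-hydroxy lactone adduct
Product: 15 (E)-alkylidene lactone, via aldol mesylate 14 (not isolated)
Conditions: MsCl, Et3N, CH2Cl2, 0 °C; then DBU, 0 → 25 °C
Reagents that add atoms: none
Why: mesylation and E1cB elimination should converge both aldol diastereomers on the conjugated E-alkylidene lactone (chain cis to the ring CH2), which is the thermodynamic isomer.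

Step 11
Reactants: 15 (E)-alkylidene lactone
Product: 16 primary alcohol
Conditions: HF·pyridine, pyridine, THF, 0 °C
Reagents that add atoms: none
Why: buffered HF·pyridine should remove the primary TBS ether well before the hindered secondary one (selective desilylation).

Step 12
Reactants: 16 primary alcohol
Product: 17 seco keto-aldehyde
Conditions: Dess–Martin periodinane, NaHCO3, CH2Cl2, 0 → 25 °C
Reagents that add atoms: none
Why: Dess–Martin oxidation gives the β-silyloxy aldehyde under near-neutral conditions without epimerizing the centers next to the ketone or the ester.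

Step 13
Reactants: 17 seco keto-aldehyde
Product: 18 macrocyclic 1,2-diol
Conditions: TiCl3(DME)1.5, Zn–Cu, DME, reflux, then 25 °C; 17 added by syringe pump over 30 h (final 0.002 M); aqueous K2CO3 work-up
Reagents that add atoms: none
Why: Low-valent titanium transfers an electron to each carbonyl, and the two titanium-bound ketyls couple between the aldehyde carbon and the ketone carbon to a titanium diolate, which is released as the 1,2-diol because deoxygenation does not set in at 25 °C. The closest known reaction type is the titanium-induced keto-aldehyde pinacol macrocyclization that gives 14-membered cembranoid 1,2-diols. The 14-membered carbocycle closes end to end, with both carbonyl oxygens held on titanium as a template, under syringe-pump dilution. The new quaternary carbinol is controlled by the adjacent PMB-oxy stereocenter from carveol: a five-membered chelate of the oxophilic titanium between the ketone oxygen and the ether oxygen (Cram chelate) should expose the face on the side of the small hydrogen, giving the syn tertiary/secondary O,O relationship; the secondary carbinol from the aldehyde is uncontrolled and is oxidized in step 14. The step needs ring closure over dimerization (dilution), carbonyl coupling over reduction of the β-substituted alkylidene lactone and the esters (room temperature), and retention of the ether oxygen next to the ketone (a chelated ether, not a halide or sulfonate).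

Step 14
Reactants: 18 macrocyclic 1,2-diol
Product: 19 macrocyclic α-ketol
Conditions: 2-iodoxybenzoic acid (IBX), DMSO/THF, 25 °C
Reagents that add atoms: none
Why: IBX oxidizes the secondary alcohol of a secondary/tertiary glycol to the α-ketol without C–C cleavage and removes the uncontrolled carbinol center.

Step 15
Reactants: 19 macrocyclic α-ketol
Product: 20 keto diol
Conditions: DDQ, CH2Cl2/pH 7 buffer, 0 → 25 °C
Reagents that add atoms: none
Why: oxidative PMB cleavage with DDQ in a wet, buffered medium frees the secondary alcohol and leaves the silyl ether, the alkenes and the α-ketol untouched.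

Step 16
Reactants: 20 keto diol
Product: 22 silyl-protected epoxy ketone, via secondary mesylate 21 (not isolated)
Conditions: MsCl, Et3N, DMAP (cat.), CH2Cl2, −10 °C; then DBU, 25 °C
Reagents that add atoms: none
Why: only the secondary alcohol is sulfonylated, and the tertiary alkoxide then displaces the mesylate (3-exo-tet SN2) with inversion at the CH carbon, so the syn diol gives the epoxide with the acyl branch and the ring CH2 cis, as in the target.

Step 17
Reactants: 22 silyl-protected epoxy ketone
Product: 23 β-hydroxy epoxy ketone
Conditions: HF·pyridine, pyridine, THF, 0 → 25 °C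
Reagents that add atoms: none
Why: buffered HF·pyridine desilylation should spare the epoxy ketone, and no base is present that could trigger retro-aldol cleavage or epimerization.

Step 18
Reactants: 23 β-hydroxy epoxy ketone
Product: 24 target CNP0108136.1
Conditions: Dess–Martin periodinane, pyridine, CH2Cl2, 0 °C
Reagents that add atoms: none
Why: Dess–Martin oxidation of the β-hydroxy ketone gives the 1,3-diketone (β,δ-diketo ester) under buffered, non-enolizing conditions, so the ester-bearing stereocenter and the acid-sensitive epoxide should survive.

Compound list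
1 | (R)-(−)-carvone, (5R)-2-methyl-5-(prop-1-en-2-yl)cyclohex-2-en-1-one | CC1=CC[C@@H](C(C)=C)CC1=O | starting material
2 | (−)-cis-carveol, (1R,5R)-2-methyl-5-(prop-1-en-2-yl)cyclohex-2-en-1-ol | CC1=CC[C@@H](C(C)=C)C[C@H]1O | intermediate
3 | syn-epoxy alcohol, 1-methyl-4-(prop-1-en-2-yl)-7-oxabicyclo[4.1.0]heptan-2-ol with epoxide oxygen, hydroxyl and isopropenyl on one face | C[C@]12O[C@H]1C[C@@H](C(C)=C)C[C@H]2O | intermediate
4 | PMB ether of 3 | C[C@]12O[C@H]1C[C@@H](C(C)=C)C[C@H]2OCc1ccc(OC)cc1 | intermediate
5 | west keto-aldehyde, (3S,5R)-5-[(4-methoxybenzyl)oxy]-6-oxo-3-(prop-1-en-2-yl)heptanal | CC(=O)[C@H](OCc1ccc(OC)cc1)C[C@H](C(C)=C)CC=O | intermediate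
6 | (S)-(5-oxooxolan-2-yl)methyl 4-methylbenzenesulfonate | O=C1CC[C@@H](COS(=O)(=O)c2ccc(C)cc2)O1 | starting material
7 | 3-[(tert-butyldimethylsilyl)oxy]propanal | O=CCCO[Si](C)(C)C(C)(C)C | starting material
8 | trans-aldol lactone, [(2S,4S)-4-{1-hydroxy-3-[(tert-butyldimethylsilyl)oxy]propyl}-5-oxooxolan-2-yl]methyl 4-methylbenzenesulfonate, both carbinol epimers | O=C1[C@H](C(O)CCO[Si](C)(C)C(C)(C)C)C[C@@H](COS(=O)(=O)c2ccc(C)cc2)O1 | intermediate
9 | bis-silyl ether lactone, secondary TBS ether of 8 | O=C1[C@H](C(O[Si](C)(C)C(C)(C)C)CCO[Si](C)(C)C(C)(C)C)C[C@@H](COS(=O)(=O)c2ccc(C)cc2)O1 | intermediate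
10 | epoxy methyl ester, methyl (2S)-3,5-bis[(tert-butyldimethylsilyl)oxy]-2-{[(2S)-oxiran-2-yl]methyl}pentanoate, epimers at C3 | COC(=O)[C@@H](C[C@H]1CO1)C(O[Si](C)(C)C(C)(C)C)CCO[Si](C)(C)C(C)(C)C | intermediate
11 | hydroxy ynol ether, methyl (2S)-3,5-bis[(tert-butyldimethylsilyl)oxy]-2-[(2S)-5-ethoxy-2-hydroxypent-4-yn-1-yl]pentanoate | COC(=O)[C@@H](C[C@H](O)CC#COCC)C(O[Si](C)(C)C(C)(C)C)CCO[Si](C)(C)C(C)(C)C | intermediate
12 | east lactone ester, methyl (2S)-3,5-bis[(tert-butyldimethylsilyl)oxy]-2-{[(2R)-5-oxooxolan-2-yl]methyl}pentanoate (same spatial arrangement at the lactone carbinol as in 6; the descriptor changes by priority only) | COC(=O)[C@@H](C[C@H]1CCC(=O)O1)C(O[Si](C)(C)C(C)(C)C)CCO[Si](C)(C)C(C)(C)C | intermediate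
13 | β-hydroxy lactone adduct of 12 and 5 (lactone α-carbon bonded to the former aldehyde carbon of 5; mixture at the two new centers) | COC(=O)[C@@H](C[C@H]1CC(C(O)C[C@@H](C(C)=C)C[C@@H](OCc2ccc(OC)cc2)C(C)=O)C(=O)O1)C(O[Si](C)(C)C(C)(C)C)CCO[Si](C)(C)C(C)(C)C | intermediate
14 | aldol mesylate, methanesulfonate of the secondary alcohol of 13 | COC(=O)[C@@H](C[C@H]1CC(C(OS(C)(=O)=O)C[C@@H](C(C)=C)C[C@@H](OCc2ccc(OC)cc2)C(C)=O)C(=O)O1)C(O[Si](C)(C)C(C)(C)C)CCO[Si](C)(C)C(C)(C)C | intermediate
15 | (E)-alkylidene lactone, open chain with methyl ketone, PMB ether, methyl ester and two TBS ethers | C=C(C)[C@H](C/C=C1\C[C@H](C[C@H](C(=O)OC)C(O[Si](C)(C)C(C)(C)C)CCO[Si](C)(C)C(C)(C)C)OC1=O)C[C@@H](OCc1ccc(OC)cc1)C(C)=O | intermediate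
16 | primary alcohol from 15 (secondary TBS ether kept) | C=C(C)[C@H](C/C=C1\C[C@H](C[C@H](C(=O)OC)C(O[Si](C)(C)C(C)(C)C)CCO)OC1=O)C[C@@H](OCc1ccc(OC)cc1)C(C)=O | intermediate
17 | seco keto-aldehyde (aldehyde at one chain end, PMB-oxy methyl ketone at the other) | C=C(C)[C@H](C/C=C1\C[C@H](C[C@H](C(=O)OC)C(O[Si](C)(C)C(C)(C)C)CC=O)OC1=O)C[C@@H](OCc1ccc(OC)cc1)C(C)=O | intermediate
18 | macrocyclic 1,2-diol (14-membered carbocycle; secondary OH at the former aldehyde carbon as an epimer mixture, tertiary OH on the methyl-bearing carbon syn to the PMB ether) | C=C(C)[C@@H]1C/C=C2\C[C@H](C[C@H](C(=O)OC)C(O[Si](C)(C)C(C)(C)C)CC(O)[C@@](C)(O)[C@H](OCc3ccc(OC)cc3)C1)OC2=O | intermediate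
19 | macrocyclic α-ketol (ketone next to the tertiary alcohol) | C=C(C)[C@@H]1C/C=C2\C[C@H](C[C@H](C(=O)OC)C(O[Si](C)(C)C(C)(C)C)CC(=O)[C@@](C)(O)[C@H](OCc3ccc(OC)cc3)C1)OC2=O | intermediate
20 | keto diol (PMB removed) | C=C(C)[C@@H]1C/C=C2\C[C@H](C[C@H](C(=O)OC)C(O[Si](C)(C)C(C)(C)C)CC(=O)[C@@](C)(O)[C@H](O)C1)OC2=O | intermediate
21 | secondary mesylate of 20 | C=C(C)[C@@H]1C/C=C2\C[C@H](C[C@H](C(=O)OC)C(O[Si](C)(C)C(C)(C)C)CC(=O)[C@@](C)(O)[C@H](OS(C)(=O)=O)C1)OC2=O | intermediate
22 | silyl-protected epoxy ketone (cis-epoxide, (S,S) at the epoxide carbons) | C=C(C)[C@@H]1C/C=C2\C[C@H](C[C@H](C(=O)OC)C(O[Si](C)(C)C(C)(C)C)CC(=O)[C@@]3(C)O[C@H]3C1)OC2=O | intermediate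
23 | β-hydroxy epoxy ketone | C=C(C)[C@@H]1C/C=C2\C[C@H](C[C@H](C(=O)OC)C(O)CC(=O)[C@@]3(C)O[C@H]3C1)OC2=O | intermediate
24 | CNP0108136.1 (14-membered carbocycle with (E)-α-alkylidene-γ-butyrolactone, methyl ester, 1,3-diketone and cis-epoxide) | C=C(C)[C@@H]1C/C=C2\C[C@H](C[C@H](C(=O)OC)C(=O)CC(=O)[C@@]3(C)O[C@H]3C1)OC2=O | target

Total step count: 18. Longest linear sequence: 14 steps (6 → 24 through steps 5–18; equally 1 → 24 through steps 1–4 and 9–18).

Steps most likely to fail

Step 13. The coupling may fail by electron transfer to the ketone with loss of the neighbouring PMB-oxy group, by reduction of the alkylidene lactone, by attack on the wrong ketone face, or by oligomerization. Fallback: make the same bond without a reductant. Aldehyde 17 is treated at high dilution with an N-mesityl bicyclic triazolium precatalyst and DBU in THF, so that the Breslow intermediate of the aldehyde adds to the ketone (intramolecular crossed aldehyde–ketone benzoin reaction). This sets out from 17, makes no new compound (entry F0) and comes back at α-ketol 19, so that step 14 is not needed. Its own weak point is that the addition is reversible.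

Step 9. The lactone enolate may pass a proton to the methyl ketone or the ester, close onto its own methyl ester (Dieckmann-type), or the later elimination may give mixed alkene geometry and epimerize the center next to the ketone. Fallback: Horner–Wadsworth–Emmons olefination. Lactone 12 is phosphorylated (LDA, ClP(O)(OEt)2, then LDA; enol phosphate to phosphonate rearrangement) to the α-(diethoxyphosphoryl) lactone ester F1, which is condensed with 5 (LiCl, DBU, MeCN, 25 °C). This sets out from 12 and comes back at 15, replacing steps 9 and 10.

Step 8. The acetylide may add to the methyl ester, the liberated alkoxide may close onto the methyl ester (the lactone forms on the wrong side), or the acid step may strip the primary silyl ether. Fallback: build the two carbons under neutral conditions. Epoxide 10 is opened with CH2=CHMgBr and CuI (cat.) at −40 °C to the homoallylic alcohol F2, hydroboration–oxidation (9-BBN; NaBO3·4H2O) gives the 1,4-diol F3, and TEMPO/PhI(OAc)2 closes it oxidatively to the lactone. This sets out from 10 and comes back at 12.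

Further compounds
F0 | step 13 | none | none
F1 | step 9 | α-(diethoxyphosphoryl) lactone ester (12 with P(O)(OEt)2 on the lactone α-carbon, both epimers there) | COC(=O)[C@@H](C[C@H]1CC(P(=O)(OCC)OCC)C(=O)O1)C(O[Si](C)(C)C(C)(C)C)CCO[Si](C)(C)C(C)(C)C
F2 | step 8 | homoallylic alcohol, methyl (2S)-3,5-bis[(tert-butyldimethylsilyl)oxy]-2-[(2R)-2-hydroxypent-4-en-1-yl]pentanoate | COC(=O)[C@@H](C[C@H](O)CC=C)C(O[Si](C)(C)C(C)(C)C)CCO[Si](C)(C)C(C)(C)C
F3 | step 8 | 1,4-diol, methyl 3,5-bis[(tert-butyldimethylsilyl)oxy]-2-(2,5-dihydroxypentyl)pentanoate with the configuration of F2 | COC(=O)[C@@H](C[C@H](O)CCCO)C(O[Si](C)(C)C(C)(C)C)CCO[Si](C)(C)C(C)(C)C
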